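Readings and results were computed for an exercise; noise was put on by code.

In a closed flask of constant volume the charged starting material stays counted. In the last alpha reading c(starting material), c(open intermediate) and c(product) add up to 101%. So the conversion X, the fraction of starting material gone, is open intermediate plus a correction, the product, and the correction is what you compute.

| flask | starting material | partner | free catalyst | temperature | remark | time |
|---|---|---|---|---|---|---|
| epsilon | 10 mM | 1.1 equiv | 5 mol% | 65 °C | run made earlier |  |
| alpha | 40 mM | 1.1 equiv | 5 mol% | 90 °C | run made earlier |  |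
| eta | 20 mM | 1.1 equiv | 7.5 mol% | 65 °C | run made earlier |  |
| alder | 20 mM | 1.10 equiv | 5 mol% | 70 °C |  | 40 min |
| larch | 20 mM | 1.10 equiv | 5 mol% | 90 °C |  | 40 min |
| ash | 20 mM | 1.10 equiv | 5 mol% | 110 °C |  | 40 min |

| run | time / min | open intermediate / % | product / % | starting material / % |
|---|---|---|---|---|
| epsilon | 2.50 | 1.2 | 1.8 | 97.8 |
| epsilon | 4.00 | 0.7 | 1.9 | 97.8 |
| epsilon | 6.00 | 2.2 | 0 | 98.1 |
| epsilon | 10.0 | 3.7 | 0 | 95.3 |
| epsilon | 15.0 | 6.0 | 0 | 93.6 |
| epsilon | 20.0 | 8.7 | 0.2 | 93.9 |
| epsilon | 30.0 | 11.7 | 0.9 | 87.8 |
| alpha | 0.500 | 2.6 | 0 | 96.8 |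
| alpha | 2.00 | 12.5 | 0.4 | 87.1 |
| alpha | 4.00 | 22.5 | 2.7 | 72.5 |
| alpha | 6.00 | 30.2 | 4.8 | 65.6 |
| alpha | 8.00 | 34.0 | 7.8 | 56.9 |
| alpha | 10.0 | 36.9 | 11.3 | 50.8 |
| alpha | 12.0 | 40.8 | 16.0 | 44.6 |
| eta | 3.00 | 3.7 | 0.1 | 97.4 |
| eta | 8.00 | 8.8 | 0 | 90.5 |
| eta | 15.0 | 16.0 | 0.3 | 82.6 |
| eta | 25.0 | 23.5 | 4.5 | 74.5 |
| eta | 30.0 | 26.0 | 3.5 | 68.8 |

(readings scatter by 1 percentage point)



- which of these there is most of at the end, counted by the starting material in it, alder (product / starting material / open intermediate)
- which of these there is most of at the end, counted by the starting material in it, larch (product / starting material / open intermediate)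
- which of these there is most of at the end, counted by the starting material in it, ash (product / starting material / open intermediate)
- final amount of the leader among these, as a percentage of the starting material charged, in alder
- final amount of the leader among these, as a percentage of the starting material charged, in larch
- final amount of the leader among these, as a percentage of the starting material charged, in ash

Take the last reading of each earlier run. Let k = ln(charged/left)/time, a pseudo-first-order constant for the loss of starting material, and divide it by c(free catalyst) as charged. Let S = t − X/k, the time integral of X under that decay: the conversion-minutes offered to the second step. Let g = c(product)/S.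

- epsilon: k 0.00434 min⁻¹, per catalyst 8.67 L mol⁻¹ min⁻¹, S 1.87 min, g 0.00481 min⁻¹
- eta: k 0.0125 min⁻¹, per catalyst 8.31 L mol⁻¹ min⁻¹, S 4.97 min, g 0.00704 min⁻¹
- alpha: k 0.0673 min⁻¹, per catalyst 33.6 L mol⁻¹ min⁻¹, S 3.77 min, g 0.0425 min⁻¹

Read the second column first. Epsilon and eta, both at 65 °C, give nearly the same value per catalyst, so k goes with the catalyst charge. Alpha's value, at 90 °C, is larger than epsilon's.

Now read the last column. Alpha's g is the product made per conversion-minute, which I call the leak constant. Epsilon's g rests on a product reading within its scatter of zero, so these rows do not separate partner from catalyst. My own choice is that g goes with c(partner)·c(free catalyst), since the partner enters the product and the catalyst carries the first step.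

Larch stands at alpha's temperature, so no temperature extrapolation enters. Its catalyst concentration is half of alpha's, which gives k = 0.0336 min⁻¹ in proportion. Its g is 0.0106 min⁻¹, a quarter of alpha's. After 40 min I reckon 26.0% starting material, S = 18.0 min, product 19.1%, and open intermediate as the remainder, 54.8%, which leads.

The forecast names starting material for alder at 64% (59% to 69%), open intermediate for larch at 41% (35% to 46%), and product for ash at 77% (66% to 90%). Of the second step it says: “This scales with catalyst or partner concentration, though the data cannot separate the two.” It agrees with my leader in larch but stands lower than my amount.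

The flasks give starting material at 64.4% in alder, open intermediate at 54.0% in larch, and open intermediate at 51.8% in ash, with product 46.0%.

    free catalyst + open intermediate ⇌ catalyst intermediate (K = 25.0 L mol⁻¹, k = 63.7 L mol⁻¹ min⁻¹, Ea = 36.0 kJ mol⁻¹, ΔH = −24.0 kJ mol⁻¹)
    starting material + free catalyst → free catalyst + open intermediate (k = 11.8 L mol⁻¹ min⁻¹, Ea = 61.0 kJ mol⁻¹)
    partner + catalyst intermediate → free catalyst + product (k = 17.5 L mol⁻¹ min⁻¹, Ea = 59.0 kJ mol⁻¹)
    (constants at 70 °C)

Open intermediate leads ash because of the return of catalyst intermediate to free catalyst and open intermediate, together with the time allowed: without the return ash holds 3.65% open intermediate, and at 400 min it holds 4.11%. Ash's simulated amounts give k = 0.100 min⁻¹, S = 30.2 min and g = 0.0152 min⁻¹, which is 1.43 times the 0.0106 min⁻¹ that alpha's leak constant 0.0425 min⁻¹ gave for larch. Scaled to 0.440 equiv of partner, that g reckons 18.4% product for the neighbour of ash with that charge, and that neighbour holds 21.8% product.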